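## Structural features

The target is a C–C linked biflavonoid made of a biochanin A unit (an isoflavone, 5,7-dihydroxy-3-(4-methoxyphenyl)chromen-4-one) and an acacetin unit (a flavone, 5,7-dihydroxy-2-(4-methoxyphenyl)chromen-4-one). The halves are joined by one biaryl bond from C8 of isoflavone ring A to C3' of flavone ring B, ortho to the flavone 4'-methoxy group. All six rings are flat and sp2-hybridised, so there is no stereocentre and no pair of neighbouring stereocentres. The only conceivable stereo element is the C8–C3' axis, which carries three ortho substituents and is left undefined in the target. The fragile points are: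
- the four phenols, two of them chelated to the C4 carbonyls;
- the two aryl methyl ethers, which must outlive the final deprotection;
- the electron-rich phloroglucinol-type rings A, which are easily over-halogenated;
- the isoflavone pyranone, whose C2 is open to hydroxide and other nucleophiles.

The real difficulty is regiochemical: in a 5,7-dioxygenated chromone, C6 and C8 are nearly equivalent nucleophilic sites, so arylating C8 of an intact isoflavone is unreliable, and the biaryl bond is hindered and electron-rich on one side. The key step exploits the open-chain precursor, in which the phloroglucinol ring already carries the aryl group next to the oxygen that becomes O1. The only hydrogen-bearing carbon ortho to that oxygen is then the future C4a, which is also activated by the ortho C5 and para C7 oxygens. An acyl carbon (future C4) held on O1 through the C2=C3 enol ether can therefore bond only to C4a, closing ring C of the isoflavone with the aryl group necessarily on C8.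

## Logic of the disconnections

**19 ⇒ 18.** The four O–C(isopropyl) bonds on O5 and O7 of both chromenone units are cut. The four phenols must appear last while the two aryl methyl ethers stay, and a secondary alkyl aryl ether is cleaved by a boron trihalide under conditions that spare a methyl ether not peri to a carbonyl. The gain is that every earlier intermediate is free of acidic, chelating or easily oxidised phenols. The demand is that the protecting group survives base, palladium catalysis and anhydrous acid, and that the last step discriminates secondary from methyl ethers.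

**18 ⇒ 16 (through 17).** The C4–C4a bond of the isoflavone is cut, opening ring C to an aryl enol ether of an α-aryl acrylic acid. Cutting here moves the C6/C8 question out of the chromone and into the substitution pattern of a simple phenol ring, where the blocked ortho carbon decides it. One ring and the whole regiochemical problem disappear. The forward step needs the carboxyl cis to the aryloxy group (or able to become so), an arene nucleophilic enough for anhydride-level activation, and an acid that leaves the ethers alone.

**16 ⇒ 15 ⇒ 11 + 14.** First the ester O–CH3 bond is restored, then the O1–C2 bond between the phenolic oxygen and the vinyl carbon is cut. C2 is the β-carbon of an acceptor-substituted alkene, so this bond is that of a vinylogous ester and forms by addition–elimination. The isoflavone C2–C3–C4 unit and ring B leave as one small acrylate, and a phenol remains. The forward steps require that the phenoxide attacks carbon and not sulfur, that the base is mild enough for the flavone, and that hydrolysis takes the ester carbonyl and not C2.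

**14 ⇒ 12 (through 13).** The future C2–C3 bond between the benzylic carbon and the one-carbon unit is cut, together with the O–S bond. The acidic benzylic position of an arylacetate accepts a formyl group in a crossed Claisen condensation. The gain is a commodity ester as starting material. The demand is sulfonylation of the enolate on oxygen.

**11 ⇒ 7 + 10.** The biaryl bond C8–C3' is cut. It is the only bond joining the two halves and is the natural place for a cross-coupling. Boron is placed on flavone ring B and the halogen on the phloroglucinol ring, because an arylboron flanked by two oxygens would protodeboronate readily. The gain is two fragments of comparable size. The demand is a coupling that tolerates a free phenol and forms a biaryl with three ortho substituents from an electron-rich bromide.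

**10 ⇒ 9 ⇒ 8.** The C–Br bond is cut, then two O–C(isopropyl) bonds. The gain is a commodity triphenol. The demands are bromination ortho to the hydroxyl and not between the two ethers, and a dialkylation stopped at the diether.

**7 ⇒ 6 ⇒ 4 (through 5) ⇒ 2 + 3, and 2 ⇒ 1.** In turn are cut the C–B bond, the flavone O1–C2 bond with its C2=C3 unsaturation, the chalcone Cα=Cβ bond, and two O–C(isopropyl) bonds. These are the standard aldol/oxidative-cyclisation cuts of a flavone, made early on a simple bromoarene. The gain is that ring A of the flavone is bought intact. The demand is that the aryl bromide survives base and the iodine-mediated oxidation, which it should.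

## Other disconnections considered

**Alternative 1:** The cut dissects isoflavone ring A at C8–C8a and C6–C7. C8a, C4a, C5 and C6 would come from 3-ethoxycyclobutenone A1, and C8 and C7 from the aryl siloxyalkyne A2. In the forward step, heating A1 with A2 would open A1 to a vinylketene and add the alkyne [2+2], with the aryl-bearing carbon bonding to the ketene carbon. A second 4π opening, 6π closure and tautomerisation would give the phenol A3.
- In favour: the aryl group is built into C8 and not introduced by substitution. The three ring A oxygens emerge differentiated: free OH on C8a for the enol ether, silyl ether on C7, ethyl ether on C5. On this point the alternative is the better plan, since the chosen route depends on a site-selective bromination (step 6) and a statistically controlled dialkylation (step 5). The conditions are neutral and thermal.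
- Against: A2 requires ynolate chemistry and is hydrolytically fragile, and A1 is a specialty reagent. A3 is only a phenol, so the pyranone would still have to be closed by an acylation like step 11. The flavone would have to be built late from the masked aldehyde on an elaborate substrate. The C5 ethyl ether would have to be cleaved beside two methyl ethers.
- Comparison: structurally both plans fix the aryl group on C8 before ring C closes. Mechanistically a pericyclic cascade steered by ketene/ynol-ether polarity stands against a polar aromatic substitution steered by a blocked position. In step economy A3 corresponds to the stage of 11 without the flavone, so three short steps (5–7) would be replaced by a longer fragment synthesis. The chosen plan is shorter.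

**Alternative 2:** The cut is the C2=C3 bond of the flavone (ring C of the acacetin unit). In the forward step the acyl ylide A4 would be heated in toluene. A4 is a phenacylidene phosphorane whose ortho oxygen carries the aroyl group of the isoflavone-bearing benzoic acid. The ylide carbon would attack the neighbouring ester carbonyl in an intramolecular Wittig reaction to give the tetra-O-methoxymethyl ether A5.
- In favour: the flavone forms under neutral, non-oxidising conditions at the correct oxidation level. The two halves are joined late through an ester, which is more convergent. The acetal protecting groups would come off with mild acid that cannot touch methyl ethers. In mildness and convergence the alternative is the equal or the better of steps 2–3 and 12.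
- Against: it addresses the easy ring. The 8-aryl isoflavone, now carrying a benzoic acid, must still be made by a closure like step 11 or by a coupling. The acetal groups are doubtful under the acid of such a closure. The ylide needs α-halogenation of a protected acetophenone, phosphonium salt formation and selective mono-O-acylation. O-to-C acyl migration can compete with the Wittig closure. The alkylating agent for the acetal groups is a carcinogen.
- Comparison: structurally the chosen plan makes the flavone first on a simple bromoarene, where harsh conditions cost nothing. Mechanistically a Wittig olefination of an ester stands against an iodine-mediated dehydrogenation. In step economy the alternative adds roughly four steps to the flavone half.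

**Alternative 3:** The cut opens ring A of the flavone unit at the bond from C4a to an oxygen-bearing ortho carbon, leading back to the linear triketo ester A6. In the forward step Mg(OMe)2 A8 would template a Claisen condensation of chain carbon C6 onto the ester carbon C1, giving the 2',4',6'-trihydroxychalcone A7.
- In favour: it is biomimetic, and ring A arrives with its three oxygens free and unprotected. Symmetry makes the two possible closures identical, so it is the equal of the chosen plan in regiochemistry and better in protecting-group count on that ring.
- Against: A6 would have to be assembled by acylating a polyanion with a cinnamoyl donor that already carries the isoflavone, under strongly basic conditions that threaten isoflavone C2. The enone of A6 is a Michael acceptor for its own enolates. The aldol mode of folding (C2 onto C7) competes and would give a resorcylate. A7 would still need an oxidative cyclisation like step 3, now with free phenols.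
- Comparison: structurally the ring made here is one the chosen plan buys intact as 1. Mechanistically a templated polyketide Claisen stands against a Claisen–Schmidt condensation on a finished ring. In step economy several uncertain steps would replace steps 1–2 for no gain in control.

Key step: step 11

Remarks on the chemistry:
- The C8–C3' axis is treated as configurationally undefined, as in the target.
- Compounds 14 and 15 are drawn as Z isomers; E isomers would be carried along, because step 11 runs under alkene-equilibrating acid.
- Checked atom by atom, 16 and 18 map onto the target. The Z descriptor of 16 is correct for carboxyl cis to aryloxy, since CO2H outranks aryl on the α-carbon and aryloxy outranks H on the β-carbon.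

## Route

Step 1
Reactants: 1 2,4,6-trihydroxyacetophenone
Product: 2 1-(2-hydroxy-4,6-diisopropoxyphenyl)ethan-1-one
Conditions: 2-bromopropane (2.2 equiv), K2CO3, DMF, 60 °C
Reagents that add atoms: 2-bromopropane, CC(C)Br
Why: Williamson etherification; the hydroxyl hydrogen-bonded to the acetyl carbonyl is the least nucleophilic, so alkylation should stop at the 4,6-diether.

Step 2
Reactants: 2 1-(2-hydroxy-4,6-diisopropoxyphenyl)ethan-1-one; 3 3-bromo-4-methoxybenzaldehyde
Product: 4 (E)-3-(3-bromo-4-methoxyphenyl)-1-(2-hydroxy-4,6-diisopropoxyphenyl)prop-2-en-1-one
Conditions: KOH (50% aq.), EtOH, 0 °C → rt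
Reagents that add atoms: none
Why: Claisen–Schmidt condensation of a methyl ketone with a non-enolisable aldehyde; E1cB dehydration of the aldol gives the conjugated E enone.

Step 3
Reactants: 4 (E)-3-(3-bromo-4-methoxyphenyl)-1-(2-hydroxy-4,6-diisopropoxyphenyl)prop-2-en-1-one
Product: 6 2-(3-bromo-4-methoxyphenyl)-5,7-diisopropoxy-4H-chromen-4-one, via flavanone 5 (not isolated)
Conditions: I2 (cat.), DMSO, 130 °C
Reagents that add atoms: none
Why: Oxidative cyclisation of a 2'-hydroxychalcone: oxa-Michael closure to flavanone 5, α-iodination and loss of HI, with DMSO re-oxidising HI to I2 so that acid does not accumulate; the aryl bromide and the ethers are spectators.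

Step 4
Reactants: 6 2-(3-bromo-4-methoxyphenyl)-5,7-diisopropoxy-4H-chromen-4-one
Product: 7 5,7-diisopropoxy-2-[4-methoxy-3-(4,4,5,5-tetramethyl-1,3,2-dioxaborolan-2-yl)phenyl]-4H-chromen-4-one
Conditions: B2pin2, PdCl2(dppf) (cat.), KOAc, 1,4-dioxane, 90 °C
Reagents that add atoms: bis(pinacolato)diboron, CC1(C)OB(OC1(C)C)B1OC(C)(C)C(C)(C)O1
Why: Miyaura borylation of an aryl bromide; the weak acetate base allows transmetalation of the diboron without triggering Suzuki homocoupling of the product.

Step 5
Reactants: 8 phloroglucinol
Product: 9 3,5-diisopropoxyphenol
Conditions: 2-bromopropane (2 equiv), K2CO3, DMF, 50 °C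
Reagents that add atoms: 2-bromopropane, CC(C)Br
Why: Williamson etherification under stoichiometric control; the secondary halide favours O- over C-alkylation, and the diether should be separable from mono- and triether by chromatography.

Step 6
Reactants: 9 3,5-diisopropoxyphenol
Product: 10 2-bromo-3,5-diisopropoxyphenol
Conditions: NBS (1.0 equiv), i-Pr2NH (cat.), CH2Cl2, −78 → 0 °C
Reagents that add atoms: N-bromosuccinimide, O=C1CCC(=O)N1Br
Why: Electrophilic aromatic bromination; the two equivalent carbons flanked by OH and one isopropoxy group are less hindered than the carbon between two isopropoxy groups, and the N-bromoamine formed from the amine catalyst is delivered ortho to the hydroxyl by hydrogen bonding.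

Step 7
Reactants: 7 5,7-diisopropoxy-2-[4-methoxy-3-(4,4,5,5-tetramethyl-1,3,2-dioxaborolan-2-yl)phenyl]-4H-chromen-4-one; 10 2-bromo-3,5-diisopropoxyphenol
Product: 11 2-[3-(2-hydroxy-4,6-diisopropoxyphenyl)-4-methoxyphenyl]-5,7-diisopropoxy-4H-chromen-4-one
Conditions: Pd(OAc)2 (cat.), SPhos (cat.), K3PO4, toluene/H2O, 90 °C
Reagents that add atoms: none
Why: Suzuki–Miyaura coupling; the bulky electron-rich ligand 2-dicyclohexylphosphino-2',6'-dimethoxybiphenyl (SPhos) should allow oxidative addition of zerovalent palladium to the electron-rich, doubly ortho-substituted bromophenol and reductive elimination of the biaryl with three ortho substituents, while boron sits on the ring less prone to protodeboronation.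

Step 8
Reactants: 12 methyl 4-methoxyphenylacetate
Product: 14 methyl (Z)-2-(4-methoxyphenyl)-3-(tosyloxy)acrylate, via sodium enolate 13 (not isolated)
Conditions: NaH, HCO2Me, THF, 0 °C → rt; then TsCl, 0 °C → rt
Reagents that add atoms: methyl formate, COC=O; p-toluenesulfonyl chloride, Cc1ccc(cc1)S(Cl)(=O)=O
Why: Crossed Claisen formylation of the arylacetate, then O-sulfonylation of the chelated sodium enolate 13 by the hard sulfonyl electrophile, which should place the tosyloxy group cis to the ester; the geometry is not critical downstream.

Step 9
Reactants: 11 2-[3-(2-hydroxy-4,6-diisopropoxyphenyl)-4-methoxyphenyl]-5,7-diisopropoxy-4H-chromen-4-one; 14 methyl (Z)-2-(4-methoxyphenyl)-3-(tosyloxy)acrylate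
Product: 15 methyl (Z)-3-{2-[5-(5,7-diisopropoxy-4-oxo-4H-chromen-2-yl)-2-methoxyphenyl]-3,5-diisopropoxyphenoxy}-2-(4-methoxyphenyl)acrylate
Conditions: Cs2CO3, DMF, rt
Reagents that add atoms: none
Why: Nucleophilic vinylic substitution by addition–elimination; 14 is a vinylogous mixed carbonic–sulfonic anhydride, so the cesium phenoxide of 11 should attack C3 rather than sulfur, and tosylate then leaves from the ester-stabilised carbanion, with retention giving the Z ether.

Step 10
Reactants: 15 methyl (Z)-3-{2-[5-(5,7-diisopropoxy-4-oxo-4H-chromen-2-yl)-2-methoxyphenyl]-3,5-diisopropoxyphenoxy}-2-(4-methoxyphenyl)acrylate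
Product: 16 (Z)-3-{2-[5-(5,7-diisopropoxy-4-oxo-4H-chromen-2-yl)-2-methoxyphenyl]-3,5-diisopropoxyphenoxy}-2-(4-methoxyphenyl)acrylic acid
Conditions: LiOH, THF/H2O, rt; then 1 M HCl, 0 °C, to pH 3
Reagents that add atoms: lithium hydroxide, [Li+].[OH-]
Why: Saponification by acyl–oxygen cleavage; the ester carbonyl should be attacked faster than the donor-deactivated β-carbon, no alcohol co-solvent is present to exchange the aryloxy group, and the base-labile isoflavone ring does not yet exist.

Step 11
Reactants: 16 (Z)-3-{2-[5-(5,7-diisopropoxy-4-oxo-4H-chromen-2-yl)-2-methoxyphenyl]-3,5-diisopropoxyphenoxy}-2-(4-methoxyphenyl)acrylic acid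
Product: 18 8-[5-(5,7-diisopropoxy-4-oxo-4H-chromen-2-yl)-2-methoxyphenyl]-5,7-diisopropoxy-3-(4-methoxyphenyl)-4H-chromen-4-one, via mixed trifluoroacetic anhydride 17 (not isolated)
Conditions: (CF3CO)2O, CH2Cl2, 0 °C → rt
Reagents that add atoms: none
Why: Intramolecular Friedel–Crafts acylation, the closest known type being the cyclodehydration of 3-aryloxyacrylic acids to chromones. Trifluoroacetic anhydride converts 16 into the mixed anhydride 17, which is polarised or ionised (assisted by the CF3CO2H released) to an acylium ion whose charge is shared with the enol-ether oxygen, O=C=C(Ar)–CH=O(+)Ar. That delocalisation lowers the C2=C3 bond order, so any E acid or E anhydride can rotate into the reactive Z arrangement and is drained through it. The acyl carbon (C4) then attacks C4a, which is ortho to O1 and to the C5 ether and para to the C7 ether, and the arenium ion loses its proton to trifluoroacetate to give the aromatic pyranone. The ring closed is the six-membered ring C (O1, C2, C3, C4, C4a, C8a), by 6-exo-trig attack on the anhydride carbonyl (6-exo-dig if the free acylium ion reacts), with C4–C4a the only new skeletal bond. No stereocentre is created. The step needs site selectivity and selective transfer of the aryloxyacryloyl group over the trifluoroacetyl group: the tether reaches only the two carbons ortho to O1, one of which is the quaternary biaryl carbon, such mixed anhydrides transfer the non-fluorinated acyl group, and moderate dilution should suppress intermolecular acylation at the free ring A carbons. The isopropyl and methyl ethers and the flavone are inert to these anhydrous acidic conditions.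

Step 12
Reactants: 18 8-[5-(5,7-diisopropoxy-4-oxo-4H-chromen-2-yl)-2-methoxyphenyl]-5,7-diisopropoxy-3-(4-methoxyphenyl)-4H-chromen-4-one
Product: 19 8-[5-(5,7-dihydroxy-4-oxo-4H-chromen-2-yl)-2-methoxyphenyl]-5,7-dihydroxy-3-(4-methoxyphenyl)-4H-chromen-4-one
Conditions: BCl3, CH2Cl2, −78 → 0 °C; then H2O
Reagents that add atoms: none
Why: Lewis-acid ether cleavage; boron coordinates each ether oxygen and chloride takes the secondary isopropyl carbon (the peri C5 ethers with chelation assistance), whereas the two methyl ethers, neither of them peri to a carbonyl, should be left intact at this temperature.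

## Compound list

1 | 2,4,6-trihydroxyacetophenone | CC(=O)c1c(O)cc(O)cc1O | starting material
2 | 1-(2-hydroxy-4,6-diisopropoxyphenyl)ethan-1-one | CC(=O)c1c(O)cc(OC(C)C)cc1OC(C)C | intermediate
3 | 3-bromo-4-methoxybenzaldehyde | COc1ccc(C=O)cc1Br | starting material
4 | (E)-3-(3-bromo-4-methoxyphenyl)-1-(2-hydroxy-4,6-diisopropoxyphenyl)prop-2-en-1-one | COc1ccc(/C=C/C(=O)c2c(O)cc(OC(C)C)cc2OC(C)C)cc1Br | intermediate
5 | 2-(3-bromo-4-methoxyphenyl)-5,7-diisopropoxychroman-4-one (racemic flavanone, not isolated) | COc1ccc(C2CC(=O)c3c(OC(C)C)cc(OC(C)C)cc3O2)cc1Br | intermediate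
6 | 2-(3-bromo-4-methoxyphenyl)-5,7-diisopropoxy-4H-chromen-4-one | COc1ccc(-c2cc(=O)c3c(OC(C)C)cc(OC(C)C)cc3o2)cc1Br | intermediate
7 | 5,7-diisopropoxy-2-[4-methoxy-3-(4,4,5,5-tetramethyl-1,3,2-dioxaborolan-2-yl)phenyl]-4H-chromen-4-one | COc1ccc(-c2cc(=O)c3c(OC(C)C)cc(OC(C)C)cc3o2)cc1B1OC(C)(C)C(C)(C)O1 | intermediate
8 | phloroglucinol | Oc1cc(O)cc(O)c1 | starting material
9 | 3,5-diisopropoxyphenol | CC(C)Oc1cc(O)cc(OC(C)C)c1 | intermediate
10 | 2-bromo-3,5-diisopropoxyphenol | CC(C)Oc1cc(O)c(Br)c(OC(C)C)c1 | intermediate
11 | 2-[3-(2-hydroxy-4,6-diisopropoxyphenyl)-4-methoxyphenyl]-5,7-diisopropoxy-4H-chromen-4-one | COc1ccc(-c2cc(=O)c3c(OC(C)C)cc(OC(C)C)cc3o2)cc1-c1c(O)cc(OC(C)C)cc1OC(C)C | intermediate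
12 | methyl 4-methoxyphenylacetate | COC(=O)Cc1ccc(OC)cc1 | starting material
13 | sodium (Z)-3-methoxy-2-(4-methoxyphenyl)-3-oxoprop-1-en-1-olate (not isolated) | COC(=O)/C(=C\[O-])c1ccc(OC)cc1.[Na+] | intermediate
14 | methyl (Z)-2-(4-methoxyphenyl)-3-(tosyloxy)acrylate | COC(=O)/C(=C\OS(=O)(=O)c1ccc(C)cc1)c1ccc(OC)cc1 | intermediate
15 | methyl (Z)-3-{2-[5-(5,7-diisopropoxy-4-oxo-4H-chromen-2-yl)-2-methoxyphenyl]-3,5-diisopropoxyphenoxy}-2-(4-methoxyphenyl)acrylate | COC(=O)/C(=C\Oc1cc(OC(C)C)cc(OC(C)C)c1-c1cc(-c2cc(=O)c3c(OC(C)C)cc(OC(C)C)cc3o2)ccc1OC)c1ccc(OC)cc1 | intermediate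
16 | (Z)-3-{2-[5-(5,7-diisopropoxy-4-oxo-4H-chromen-2-yl)-2-methoxyphenyl]-3,5-diisopropoxyphenoxy}-2-(4-methoxyphenyl)acrylic acid | OC(=O)/C(=C\Oc1cc(OC(C)C)cc(OC(C)C)c1-c1cc(-c2cc(=O)c3c(OC(C)C)cc(OC(C)C)cc3o2)ccc1OC)c1ccc(OC)cc1 | intermediate
17 | mixed anhydride of 16 with trifluoroacetic acid, Z (not isolated) | O=C(OC(=O)C(F)(F)F)/C(=C\Oc1cc(OC(C)C)cc(OC(C)C)c1-c1cc(-c2cc(=O)c3c(OC(C)C)cc(OC(C)C)cc3o2)ccc1OC)c1ccc(OC)cc1 | intermediate
18 | 8-[5-(5,7-diisopropoxy-4-oxo-4H-chromen-2-yl)-2-methoxyphenyl]-5,7-diisopropoxy-3-(4-methoxyphenyl)-4H-chromen-4-one | COc1ccc(-c2coc3c(-c4cc(-c5cc(=O)c6c(OC(C)C)cc(OC(C)C)cc6o5)ccc4OC)c(OC(C)C)cc(OC(C)C)c3c2=O)cc1 | intermediate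
19 | 8-[5-(5,7-dihydroxy-4-oxo-4H-chromen-2-yl)-2-methoxyphenyl]-5,7-dihydroxy-3-(4-methoxyphenyl)-4H-chromen-4-one (CNP0117905.0) | COc1ccc(-c2coc3c(-c4cc(-c5cc(=O)c6c(O)cc(O)cc6o5)ccc4OC)c(O)cc(O)c3c2=O)cc1 | target

## Step count and least certain steps

Total: 12 steps. Longest linear sequence: 9 steps (1, 2, 3, 4, 7, 9, 10, 11, 12). Steps 5–6 and step 8 are side branches.

**Step 11 (key step).** The mixed anhydride may be too weakly electrophilic because the β-aryloxy donor stabilises it. Closure would then be slow, and trifluoroacetylation or intermolecular acylation at the free ring A carbons, or acid cleavage of the enol ether on work-up, could take over. The fallback gives up the C4–C4a closure and forms the biaryl bond last; it sets out from 7 and returns at 18. Purchased biochanin A F1 would be alkylated on both hydroxyls (2-bromopropane, K2CO3, DMF, 80 °C) to 5,7-diisopropoxy-3-(4-methoxyphenyl)-4H-chromen-4-one F2. Electrophilic iodination (N-iodosuccinimide, catalytic CF3CO2H, MeCN) should go to C8, since C6 lies between two isopropoxy groups, giving 8-iodo-5,7-diisopropoxy-3-(4-methoxyphenyl)-4H-chromen-4-one F3. Suzuki–Miyaura coupling of F3 with 7 (Pd(OAc)2, SPhos, K3PO4, toluene/H2O, 90 °C) would give 18.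

**Step 6.** Site control may be lost, with bromination para to the hydroxyl (between the two ethers) or double bromination, because all three free ring carbons are strongly activated. The two possible monobromides differ in symmetry, so the outcome can be read from the aromatic proton pattern before material is committed. The fallback replaces electrophilic substitution by directed metalation; it sets out from 9 and returns at 10. Compound 9 would be protected (chloromethyl methyl ether, i-Pr2NEt, CH2Cl2) as 1,3-diisopropoxy-5-(methoxymethoxy)benzene F4. Lithiation with n-BuLi in THF at 0 °C should be steered by chelation to the acetal oxygens to the carbon between the acetal and an isopropoxy group. Quenching with 1,2-dibromotetrachloroethane would give 2-bromo-1,5-diisopropoxy-3-(methoxymethoxy)benzene F5, and HCl in MeOH would release 10.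

**Step 7.** Oxidative addition to the phenoxide-bearing, doubly ortho-substituted bromide may be slow, so that protodeboronation or homocoupling of 7 consumes the boronate. The fallback changes the order of bond formation so that the coupling partner is no longer a phenoxide; it sets out from 10 and returns at 15, bypassing 11. Compound 10 would first be alkenylated with 14 (Cs2CO3, DMF, rt) to methyl (Z)-3-(2-bromo-3,5-diisopropoxyphenoxy)-2-(4-methoxyphenyl)acrylate F6. F6 would then be coupled with 7 under anhydrous conditions (Pd(OAc)2, SPhos, K3PO4, toluene, 100 °C) to give 15.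

**Step 9.** Sulfonyl transfer may compete, with the phenoxide attacking sulfur and not C3; the hindered ortho-aryl phenoxide may also add slowly. The fallback removes the sulfur electrophile; it sets out from 12 and 11 and returns at 15. Enolate 13, made from 12 as in the first half of step 8, would be treated with the chloroiminium reagent from (COCl)2 and DMF in CH2Cl2 to give methyl (Z)-3-chloro-2-(4-methoxyphenyl)acrylate F7. This is drawn as Z, but either geometry would serve. Addition–elimination of 11 to F7 (Cs2CO3, DMF, rt to 50 °C) would give 15.

**Step 10.** Hydroxide may add at C3 and expel the phenoxide of 11 in place of attacking the ester carbonyl, or may open the flavone pyranone on prolonged exposure.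

## Further compounds

F1 | step 11 | biochanin A, 5,7-dihydroxy-3-(4-methoxyphenyl)-4H-chromen-4-one (purchased) | COc1ccc(-c2coc3cc(O)cc(O)c3c2=O)cc1
F2 | step 11 | 5,7-diisopropoxy-3-(4-methoxyphenyl)-4H-chromen-4-one | COc1ccc(-c2coc3cc(OC(C)C)cc(OC(C)C)c3c2=O)cc1
F3 | step 11 | 8-iodo-5,7-diisopropoxy-3-(4-methoxyphenyl)-4H-chromen-4-one | COc1ccc(-c2coc3c(I)c(OC(C)C)cc(OC(C)C)c3c2=O)cc1
F4 | step 6 | 1,3-diisopropoxy-5-(methoxymethoxy)benzene | COCOc1cc(OC(C)C)cc(OC(C)C)c1
F5 | step 6 | 2-bromo-1,5-diisopropoxy-3-(methoxymethoxy)benzene | COCOc1cc(OC(C)C)cc(OC(C)C)c1Br
F6 | step 7 | methyl (Z)-3-(2-bromo-3,5-diisopropoxyphenoxy)-2-(4-methoxyphenyl)acrylate | COC(=O)/C(=C\Oc1cc(OC(C)C)cc(OC(C)C)c1Br)c1ccc(OC)cc1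
F7 | step 9 | methyl (Z)-3-chloro-2-(4-methoxyphenyl)acrylate | COC(=O)/C(=C\Cl)c1ccc(OC)cc1
A1 | alternative 1 | 3-ethoxycyclobut-2-en-1-one | CCOC1=CC(=O)C1
A2 | alternative 1 | 2-{4-methoxy-3-[(triisopropylsilyloxy)ethynyl]phenyl}-1,3-dioxolane | COc1ccc(C2OCCO2)cc1C#CO[Si](C(C)C)(C(C)C)C(C)C
A3 | alternative 1 | 2-[5-(1,3-dioxolan-2-yl)-2-methoxyphenyl]-5-ethoxy-3-(triisopropylsilyloxy)phenol | CCOc1cc(O)c(-c2cc(C3OCCO3)ccc2OC)c(O[Si](C(C)C)(C(C)C)C(C)C)c1
A4 | alternative 2 | 2-[2-oxo-2-(triphenylphosphoranylidene)acetyl... ylide: 3,5-bis(methoxymethoxy)-2-[(triphenylphosphoranylidene)acetyl]phenyl 3-[5,7-bis(methoxymethoxy)-3-(4-methoxyphenyl)-4-oxo-4H-chromen-8-yl]-4-methoxybenzoate | COCOc1cc(OCOC)c(C(=O)C=P(c2ccccc2)(c2ccccc2)c2ccccc2)c(OC(=O)c2ccc(OC)c(-c3c(OCOC)cc(OCOC)c4c(=O)c(-c5ccc(OC)cc5)coc34)c2)c1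
A5 | alternative 2 | tetra-O-methoxymethyl ether of the target | COCOc1cc(OCOC)c2c(=O)cc(-c3ccc(OC)c(-c4c(OCOC)cc(OCOC)c5c(=O)c(-c6ccc(OC)cc6)coc45)c3)oc2c1
A6 | alternative 3 | methyl (E)-9-{3-[5,7-bis(methoxymethoxy)-3-(4-methoxyphenyl)-4-oxo-4H-chromen-8-yl]-4-methoxyphenyl}-3,5,7-trioxonon-8-enoate | COC(=O)CC(=O)CC(=O)CC(=O)/C=C/c1ccc(OC)c(-c2c(OCOC)cc(OCOC)c3c(=O)c(-c4ccc(OC)cc4)coc23)c1
A7 | alternative 3 | (E)-3-{3-[5,7-bis(methoxymethoxy)-3-(4-methoxyphenyl)-4-oxo-4H-chromen-8-yl]-4-methoxyphenyl}-1-(2,4,6-trihydroxyphenyl)prop-2-en-1-one | O=C(/C=C/c1ccc(OC)c(-c2c(OCOC)cc(OCOC)c3c(=O)c(-c4ccc(OC)cc4)coc23)c1)c1c(O)cc(O)cc1O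
A8 | alternative 3 | magnesium methoxide, Mg(OMe)2 | CO[Mg]OC
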